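(The constants used here belong to no real substance; the rest is arithmetic.)

A slow feed hands out its partners over time, so I begin with what the first end groups do in west while they wait.

| flask | first end groups | second end groups | time | remark |
|---|---|---|---|---|
| north-east | 5.0 × 10⁻⁴ M (fed, over 12 s) | 0.490 mM | 30 s | all else is in the flask from the start; the feed brings no volume worth counting |
| east | 5.0 × 10⁻⁴ M | 0.490 mM | 30 s | everything together at the start |
| west | 5.0 × 10⁻⁴ M | 0.490 mM (fed, over 12 s) | 30 s | all else is in the flask from the start; the feed brings no volume worth counting |

    links ⇌ isomer of the product (K1 = 1.7, k1 = 0.025 /s)
    crystals ⇌ by-product, rate k2*(cs2 - [by-product]) while solid is left; crystals form when [by-product] > cs2 (cs2 = 0.077 mM, k2 = 1.3 /s)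
    2 first end groups → homo dimer (k3 = 1200 /M/s)
    first end groups + second end groups ⇌ links + by-product (K4 = 1.6, k4 = 15000 /M/s)

1. the flask that comes out highest in amount of links, in percent of the first end groups charged, or "all alike" when all lie within 1.5 percentage points (north-east / east / west / all alike)
2. links at the end, in percent of the first end groups charged, north-east
3. links at the end, in percent of the first end groups charged, east
4. links at the end, in percent of the first end groups charged, west

- a species is counted by the first end groups in it: one homo dimer counts as two
- amounts and yields of by-product count crystals too
- a doubled species enters its step squared and goes two at a time
- given per volume of solution although it is solid: crystals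
- run time (north-east): 30 s

On paper the second end groups are the limiting reagent, at 0.980 equivalents, yet in west the first end groups look like the ones in danger, and these two things do not seem to go together.

I write the balance of the second end groups in west: the charge equals what is free plus what sits in links and isomer of the product. They enter at 0.0408 mM/s, but the first half-life of the first end groups by dimerising is 0.833 s, far shorter than the 12 s feed.

Dimerising falls with the square of the first end groups, and in west it uses them as fast as the feed arrives at 0.130 mM. I call this the crossover level: the level of first end groups at which dimerising and feed are equal.

At that level the first half-life is 3.19 s, and in that time the feed brings about the same amount. So I reckon that links and isomer of the product together reach about the crossover level in west, 26.1% of the charge, and that 73.4% of the second end groups stay free.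

Links and isomer of the product relax with a half-life of 17.5 s in west, which, counted from the start, leaves links 56.2% of the pair, so I expect 14.7% links in west. My reckoning goes no further than west.

The forecast gives 28% for north-east, 24% for east and 19% for west, so north-east comes first. Its ground for west is that “feeding the second end groups leaves the first end groups concentrated and unpartnered early on”. Its west figure is higher than mine.

The flasks give 30.8% for north-east, 25.5% for east and 13.2% for west, so north-east comes first and the forecast's west stands above the result.

In west, the midpoint of the dimerising turnover up to the asked time falls at 0.526 s, earlier than that of the coupling at 2.08 s, and at 30.0 s links and isomer of the product hold 22.6% of the charge, with 1.7% of the first end groups and 77% of the second left. The neighbour of west charged with 8.5 × 10⁻⁴ M of first end groups has the same feed and crossover level, now 15.3% of its charge, and it holds 14.1% in links and isomer of the product, of which 8.25% is links.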